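the same everywhere: substrate 31 mM

| flask | free catalyst | remark | time |
|---|---|---|---|
| larch | 0.28 mol% | run made earlier |  |
| cedar | 0.44 mol% | run made earlier |  |
| flask | 0.2 mol% |  | 4.0 h |

| run | time / h | target / % |
|---|---|---|
| larch | 0.250 | 52.3 |
| larch | 0.833 | 15.4 |
| larch | 1.33 | 9.1 |
| larch | 2.00 | 6.5 |
| larch | 3.00 | 6.2 |
| larch | 4.00 | 5.6 |
| cedar | 0.250 | 52.5 |
| cedar | 0.833 | 16.9 |
| cedar | 1.33 | 9.2 |
| cedar | 2.00 | 7.1 |
| cedar | 3.00 | 6.7 |
| cedar | 4.00 | 6.3 |

(standard deviation of a reading: 0.3 percentage points)

- a species is counted by the substrate in it: one self-condensation product counts as two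
- the numbers in the tables scatter by 0.3 percentage points (one standard deviation)
- steps under discussion: catalyst intermediate A -> catalyst intermediate B; target <-> isomer of the product; catalyst intermediate B -> spent catalyst; 2 substrate -> self-condensation product; substrate + free catalyst -> catalyst intermediate A; catalyst intermediate B -> free catalyst + target

- how much target there is at 4.0 h, in percent of the substrate charged
- amount of target if the flask were left three thousand times as long, in percent of the substrate charged

1. Put the flask on a ladder of time scales and count in powers of ten. The lowest rung lies under the first reading: at 0.250 h the larch run already shows 52.3% target, and c(target) falls from there.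

2. The top of the ladder gives the level it falls to. Averaging the last two readings gives a plateau of 5.90% for larch and 6.50% for cedar.

3. The middle rung comes from the first two larch readings, where the excess falls one power of ten in 0.846 h. That is the decade time, the time in which the excess of c(target) over its plateau falls one power of ten. Cedar, at its higher loading, reads 0.903 h.

4. Now the flask. If it keeps this decade time, the span from 0.250 h to 4.0 h holds 4.43 decades. A larch-sized excess then shrinks to 0.0017 percentage points, far less than the scatter of 0.3 points. So I read both questions as asking for the flask's plateau, and I take the larch 5.90% for both, though the lower loading may shade it down.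

5. The forecast goes lower than my figure, to 5.3% and 5.1%: “Extrapolating to 0.2 mol% gives about 0.9 times larch, or roughly 5.3%”.

6. The flask gives 5.95% at 4.0 h and 5.94% for the long stay asked about.

    catalyst intermediate A → catalyst intermediate B (k = 4.50 s⁻¹)
    target ⇌ isomer of the product (K = 13.0, k = 6.70 × 10⁻⁴ s⁻¹)
    catalyst intermediate B → spent catalyst (k = 0.00410 s⁻¹)
    2 substrate → self-condensation product (k = 0.0390 M⁻¹ s⁻¹)
    substrate + free catalyst → catalyst intermediate A (k = 190 M⁻¹ s⁻¹)
    catalyst intermediate B → free catalyst + target (k = 17.0 s⁻¹)

At 40.0 h the flask still holds 5.94%. Back down the ladder, this flask stands at 16.7% at 0.800 h, which is 11 points above its plateau. Going on to 1.0 h takes 0.236 of a decade, so the decade time predicts 12.2%. The same flask read at 1.0 h holds 12.4%.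

(Readings and results are simulated on assumed constants, noise included.)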